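The violet run is slow: after 40.0 h it still holds 31% of its charge as free monomer, and the question for Wednesday's and Saturday's stands at 3.0 d.

| flask | free monomer | initiator | remark | time |
|---|---|---|---|---|
| violet | 13 mM (fed, over 25 h) | 40 µM | run made earlier |  |
| grey | 40 mM (fed, over 25 h) | 40 µM | run made earlier |  |
| Wednesday's | 20 mM (fed, over 25 h) | 40 µM |  | 3.0 d |
| Saturday's | 20 mM (fed, over 25 h) | 12 µM |  | 3.0 d |

| run | time / h | monomer in chains / % | free monomer / % |
|---|---|---|---|
| violet | 5.00 | 3 | 18 |
| violet | 15.0 | 21 | 42 |
| violet | 30.0 | 56 | 46 |
| violet | 40.0 | 71 | 31 |
| grey | 3.00 | 4 | 12 |
| grey | 8.00 | 7 | 25 |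
| grey | 20.0 | 35 | 43 |
| grey | 40.0 | 64 | 35 |

(standard deviation of a reading: 2 percentage points)

* which of the two ends with the longer chains by the average number of monomer units in a chain (chains begun, living or dead) ("neither" if they lie within 10%) (Wednesday's / Saturday's / neither)
* average number of monomer units in a chain (chains begun, living or dead) at the end, Wednesday's
* average number of monomer units in a chain (chains begun, living or dead) at the end, Saturday's

- the average divides the monomer in chains by the number of chains begun, living and dead together
- the earlier runs do not show the number of chains; that part of a forecast is a guess
- percentages count the whole charge, also what has not yet gone in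
- no earlier run changes the charge of initiator; that part of a forecast is a guess

Take the length as

length = c(monomer in chains) / c(chains begun)

and test each input. Monomer charge: violet and grey differ in it by a factor of 3.08, yet at 40.0 h they read 31% and 35% free, so at 40 µM of initiator the percentages barely move between these runs and length scales with the charge. Feed: each of the flasks here is fed over 25 h, so the runs hold it fixed; leave it. Chains begun: no run shows them, so guess one per initiator; an error here passes straight into the length. The percentage reacted remains, and that is the number to get.

After the feed, define the exposure E = ln(charge / free monomer left); in a pseudo-first-order view it grows each hour by the rate constant of that hour. The two runs give a mean of 1.11 at 40.0 h, and violet's late slope is 0.0395 h⁻¹. Assuming the slope fades, count the remaining hours at half of it, which gives 1.74 for Wednesday's. Divide by the initiator charge to get the exposure per initiator, 43.5 mM⁻¹, and guess that it holds between flasks.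

Wednesday's: E = 1.74, reacted 82.4%, length 412

Saturday's: E = 0.523, reacted 40.7%, length 678

The forecast names Saturday's as longer, with 430 and 800: “about 10 mM over 12 µM gives roughly 800 units”. Both my figures are lower.

The flask gives 388 for Wednesday's and 621 for Saturday's, so Saturday's ends longer.

    free monomer + living end → monomer in chains + living end, rate k1*[living end]*[free monomer] (k = 45.0 M⁻¹ min⁻¹)
    living end → dead end (k = 8.00 × 10⁻⁴ min⁻¹)
    free monomer + initiator → living end + monomer in chains (k = 0.780 M⁻¹ min⁻¹)

The difference in initiator charge is the main reason for the gap: Saturday's flask ends at 621, against 388 without that difference. Read from the end states, exposure per initiator is 37.5 mM⁻¹ on Wednesday's and 38.9 mM⁻¹ on Saturday's, both below the reckoned 43.5 mM⁻¹. Apply 37.5 mM⁻¹ to the neighbour flask, Saturday's with 0.030 mM of initiator: it predicts 67.5% reacted, and that flask holds 68.0% in chains, at length 453.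

The earlier runs and the new flask stem from a simulated flask for an exercise, noise included.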